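The runs stem from a simulated flask from invented constants, and the scatter is random.

In the violet run, which is the very flask asked about followed so far, target cannot have slowed for want of dissolved substrate: at 40.0 s dissolved substrate still reads 62.8%, against 63.7% at 10.0 s.

the same everywhere: solid substrate 0.50 mM

|  | reagent | remark | time |
|---|---|---|---|
| violet | 1 mM | the very flask that is asked about, followed so far |  |
| flask | 1.00 mM |  | 3.0 min |

violet run (percent of the solid substrate charged)

| time / s | target / % | dissolved substrate / % |
|---|---|---|
| 10.0 | 21.0 | 63.7 |
| 15.0 | 25.4 | 64.1 |
| 25.0 | 30.3 | 63.8 |
| 40.0 | 30.7 | 62.8 |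

(each reading ± 0.5 percentage points)

1. how much target there is at 3.0 min, in percent of the solid substrate charged
2. concentration of dissolved substrate in solution at 3.0 min, in percent of saturation

- solid, in amounts per volume of the solution: solid substrate
- at the start none of the solid substrate is in solution
- dissolved substrate means what is dissolved; the solid is not counted in it

So I reckon in rates. Over the first 10.0 s the violet run makes target at 0.0210 s⁻¹ as a fraction of the charge, and between 15.0 s and 25.0 s at 0.00490 s⁻¹, which is 4.29 times slower. Dissolved substrate holds near 63.8%, so I treat this as a pseudo-first-order fall with constant 0.0970 s⁻¹, which by 40.0 s has cut the making rate 29.8 times.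

Carried from 25.0 s to 40.0 s, that rate should add 2.4 percentage points, but the readings add 0.4 points, which is less, though each reading scatters by 0.5 points. I read the shortfall as a leak, the fraction of target lost per unit time, 0.00434 s⁻¹. Leak times time counts turnovers of target: 0.607 from 40.0 s to 3.0 min, which leaves about 16.7% of target.

The forecast differs: it gives 31% (29.8% to 33%) of target and 100% (96% to 101%) of saturation, holding that “nothing further should happen by 180 s”.

    solid substrate ⇌ dissolved substrate, rate k1*(cs1 - [dissolved substrate]) while solid is left; crystals form when [dissolved substrate] > cs1 (solubility = 0.320 mM, k = 1.50 s⁻¹)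
    target ⇌ isomer of the product (K = 21.0, k = 0.00740 s⁻¹)
    dissolved substrate + reagent → target (k = 74.0 M⁻¹ s⁻¹)
    2 reagent → self-condensation product (k = 65.0 M⁻¹ s⁻¹)
    reagent → side product (k = 0.0330 s⁻¹)

The flask gives 12.5% of target and 93.2% of saturation. Dissolved substrate and reagent made target while reagent fell to 14.8% of its charge at 0.300 min and 0.200% at 1.50 min, with 30.0% of target standing at 0.750 min. Target meanwhile kept turning into isomer of the product, which reached 27.8% at 3.00 min, when solid substrate stood at 0%. From the 40.0 s reading the flask shows 0.895 turnovers against my 0.607. For the same flask read at 8.0 min, the leak counts 1.91 turnovers and so 4.56% of target, and that flask holds 2.88%.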